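**Assumption:** Isopoegin B as drawn has no stereocentre and no stereogenic alkene, so there is no enantiomer to select. The two transient stereocentres (epoxide 8, formyl ketone 9) are racemic and are erased when the chromone forms.

## Retrosynthetic overview

1. The usual disconnection (Suzuki coupling of a 3-iodochromone with a prenylated arylboronate) is not used. The target comes from its 2',4'-bis-MOM ether, whose pyranone ring (O1–C2) is closed last from an α-formyl deoxybenzoin.
2. Key step: the α-formyl deoxybenzoin arises by a BF3-triggered 1,2-acyl shift of a trans-chalcone epoxide. This makes the C3–C4 bond by rearrangement, and the only oxidant in the route (HOO⁻) cannot touch the prenyl group.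
3. The epoxide comes from Weitz–Scheffer epoxidation of a chalcone, itself a Claisen–Schmidt product of an A-ring acetophenone and a B-ring aldehyde. The A-ring is symmetric, so either phenol can close the ring.
4. The B-ring aldehyde comes from symmetric 4,6-dibromoresorcinol by two successive Br/Li exchanges (prenyl, then CHO), so the halogens fix the regiochemistry.
5. Ring order: both benzene rings are bought; a transient oxirane is made and opened; the pyranone is formed last. Allyl groups on the A-ring are removed before the B-ring MOM groups, so the A-ring phenol, not the 2'-OH, captures the formyl carbon.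

## Forward route

**Step 1**
Reactants: 1, 1-(2,6-dihydroxy-4-methoxyphenyl)ethan-1-one
Product: 2, 1-[4-methoxy-2,6-bis(allyloxy)phenyl]ethan-1-one
Conditions: allyl bromide (2.5 equiv), K2CO3, DMF, 60 °C
Reagents that add atoms: allyl bromide, C=CCBr
Why: Williamson etherification of both chelated phenols; allyl ethers survive KOH, HOO⁻ and cold BF3 and are later removed by Pd(0) without touching MOM or the prenyl group.

**Step 2**
Reactants: 3, 4,6-dibromobenzene-1,3-diol
Product: 4, 1,5-dibromo-2,4-bis(methoxymethoxy)benzene
Conditions: MOMCl (2.6 equiv), i-Pr2NEt, CH2Cl2, 0 °C → rt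
Reagents that add atoms: chloromethyl methyl ether, COCCl
Why: Standard MOM acetal protection of phenols; MOM ethers tolerate organolithiums, hydroxide and peroxide.

**Step 3**
Reactants: 4, 1,5-dibromo-2,4-bis(methoxymethoxy)benzene
Product: 5, 1-bromo-2,4-bis(methoxymethoxy)-5-(3-methylbut-2-en-1-yl)benzene
Conditions: n-BuLi (1.05 equiv), THF, −78 °C; CuBr·SMe2 (10 mol %), prenyl bromide, −78 → 0 °C
Reagents that add atoms: prenyl bromide, CC(C)=CCBr
Why: Mono bromine–lithium exchange on the symmetric dibromide followed by Cu-assisted SN2 alkylation with a primary allylic bromide gives the linear prenyl arene as a single regioisomer.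

**Step 4**
Reactants: 5, 1-bromo-2,4-bis(methoxymethoxy)-5-(3-methylbut-2-en-1-yl)benzene
Product: 6, 2,4-bis(methoxymethoxy)-5-(3-methylbut-2-en-1-yl)benzaldehyde
Conditions: n-BuLi (1.1 equiv), THF, −78 °C; DMF; aq. NH4Cl
Reagents that add atoms: N,N-dimethylformamide, CN(C)C=O
Why: Second bromine–lithium exchange (much faster than benzylic deprotonation at −78 °C) and Bouveault formylation place CHO exactly where the chromone will be attached.

**Step 5**
Reactants: 2, 1-[4-methoxy-2,6-bis(allyloxy)phenyl]ethan-1-one; 6, 2,4-bis(methoxymethoxy)-5-(3-methylbut-2-en-1-yl)benzaldehyde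
Product: 7, (E)-1-[4-methoxy-2,6-bis(allyloxy)phenyl]-3-[2,4-bis(methoxymethoxy)-5-(3-methylbut-2-en-1-yl)phenyl]prop-2-en-1-one
Conditions: 50 % aq. KOH, EtOH, rt, 36 h
Reagents that add atoms: none
Why: Claisen–Schmidt condensation of the only enolisable partner (the methyl ketone) with a non-enolisable aldehyde gives the thermodynamic E-chalcone; all four ethers are base-stable.

**Step 6**
Reactants: 7, the E-chalcone
Product: 8, rac-trans-[4-methoxy-2,6-bis(allyloxy)phenyl]{3-[2,4-bis(methoxymethoxy)-5-(3-methylbut-2-en-1-yl)phenyl]oxiran-2-yl}methanone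
Conditions: 30 % H2O2, 2 M NaOH, MeOH–THF, 0 °C → rt; purify on Et3N-deactivated silica
Reagents that add atoms: hydrogen peroxide, OO
Why: Weitz–Scheffer nucleophilic epoxidation: HOO⁻ adds only to the enone, leaving the prenyl and allyl alkenes untouched, and gives the racemic trans epoxide, whose stereocentres are destroyed later.

**Step 7 (key step)**
Reactants: 8, the trans-chalcone epoxide
Product: 9, 2-[2,4-bis(methoxymethoxy)-5-(3-methylbut-2-en-1-yl)phenyl]-3-[4-methoxy-2,6-bis(allyloxy)phenyl]-3-oxopropanal (racemic, largely enolised)
Conditions: BF3·OEt2 (1.2 equiv), CH2Cl2, −78 → −30 °C, 20 min; sat. NaHCO3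
Reagents that add atoms: none
Why: House–Meinwald (semipinacol-type) rearrangement: BF3 opens the epoxide at the benzylic carbon, whose cation is stabilised by the 2,4-dialkoxyaryl ring, and the aroyl group shifts 1,2 to give the α-formyl deoxybenzoin; short, cold exposure spares MOM, allyl and prenyl.

**Step 8**
Reactants: 9, the α-formyl deoxybenzoin
Product: 10, 5-hydroxy-7-methoxy-3-[2,4-bis(methoxymethoxy)-5-(3-methylbut-2-en-1-yl)phenyl]-4H-chromen-4-one
Conditions: morpholine (10 equiv), THF, rt, 1 h; then Pd(PPh3)4 (5 mol %), rt; then AcOH, 50 °C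
Reagents that add atoms: none
Why: Morpholine first converts the β-ketoaldehyde to its enaminone (preventing Tsuji–Trost C-allylation) and then scavenges the π-allyl-Pd from Tsuji–Trost O-deallylation; on acidification one of the two equivalent A-ring phenols adds to the enaminone carbon and expels morpholine (enaminone-to-chromone cyclocondensation) while the still-protected 2'-oxygen cannot form a benzofuran.

**Step 9**
Reactants: 10, the 2',4'-bis-MOM isoflavone
Product: 11, Isopoegin B, 3-[2,4-dihydroxy-5-(3-methylbut-2-en-1-yl)phenyl]-5-hydroxy-7-methoxy-4H-chromen-4-one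
Conditions: 3 M aq. HCl, MeOH–THF, 45 °C, 1–2 h (stop at full conversion)
Reagents that add atoms: none
Why: Acid-catalysed acetal hydrolysis removes both MOM groups; the chromone, the aryl methyl ether, the chelated 5-OH and (with short, mild exposure) the prenyl group survive.

## Compound list

1 | 1-(2,6-dihydroxy-4-methoxyphenyl)ethan-1-one | CC(=O)c1c(O)cc(OC)cc1O | starting material
2 | 1-[4-methoxy-2,6-bis(allyloxy)phenyl]ethan-1-one | CC(=O)c1c(OCC=C)cc(OC)cc1OCC=C | intermediate
3 | 4,6-dibromobenzene-1,3-diol | Oc1cc(O)c(Br)cc1Br | starting material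
4 | 1,5-dibromo-2,4-bis(methoxymethoxy)benzene | COCOc1cc(OCOC)c(Br)cc1Br | intermediate
5 | 1-bromo-2,4-bis(methoxymethoxy)-5-(3-methylbut-2-en-1-yl)benzene | COCOc1cc(OCOC)c(CC=C(C)C)cc1Br | intermediate
6 | 2,4-bis(methoxymethoxy)-5-(3-methylbut-2-en-1-yl)benzaldehyde | COCOc1cc(OCOC)c(CC=C(C)C)cc1C=O | intermediate
7 | (E)-chalcone from 2 and 6 | COCOc1cc(OCOC)c(CC=C(C)C)cc1/C=C/C(=O)c1c(OCC=C)cc(OC)cc1OCC=C | intermediate
8 | trans-chalcone epoxide (racemic; 2R,3S enantiomer drawn) | COCOc1cc(OCOC)c(CC=C(C)C)cc1[C@@H]1O[C@H]1C(=O)c1c(OCC=C)cc(OC)cc1OCC=C | intermediate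
9 | α-formyl deoxybenzoin (racemic/enolised; stereocentre not retained) | COCOc1cc(OCOC)c(CC=C(C)C)cc1C(C=O)C(=O)c1c(OCC=C)cc(OC)cc1OCC=C | intermediate
10 | 2',4'-bis-MOM ether of Isopoegin B | COc1cc(O)c2c(=O)c(-c3cc(CC=C(C)C)c(OCOC)cc3OCOC)coc2c1 | intermediate
11 | Isopoegin B | COc1cc(O)c2c(=O)c(-c3cc(CC=C(C)C)c(O)cc3O)coc2c1 | target

## Step count and main risks

Total steps: 9. Longest linear sequence: 8 (3 → 4 → 5 → 6 → 7 → 8 → 9 → 10 → 11; step 1 is the convergent branch).

Steps most likely to fail, each with a fallback that changes the approach: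

1. **Step 7 (BF3 1,2-acyl shift).** Hydride shift to a 1,2-diketone, fluorohydrin formation or Lewis-acid damage to MOM/prenyl could compete. Fallback: drop the rearrangement and make the same 1,3-dicarbonyl array by Pd-catalysed enolate α-arylation of ketone 2 with bromide 5, then DMF-DMA to the enaminone, which enters Step 8 at the Pd(0)/AcOH stage.
2. **Step 6 (Weitz–Scheffer epoxidation).** The enone is donor-rich and hindered, and the epoxide is acid-labile. Fallback: bypass the chalcone with a Darzens condensation of aldehyde 6 with the α-chloro ketone derived from 2, forming epoxide 8 directly.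
3. **Step 9 (acidic MOM removal beside the prenyl group).** The 4'-OH can cyclise onto the prenyl group to give a 2,2-dimethylchroman, or the alkene can hydrate. Fallback: swap the protecting-group roles from the start (A-ring bis-MOM, B-ring bis-allyl), so the acid step runs while the phenol next to the prenyl is still capped and the final step is a neutral Pd(0) deallylation.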